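(The runs were generated by integration with made-up constants; the scatter is artificial.)

Reading the runs at their last time, 55 min, we find that the grey run has turned 54.9% of its G into L. That is the figure we lean on for your quick number on the violet run, whose charge holds X to G at the grey ratio of 1.10, so that by the charge and the overall equation G is the limiting reagent in both.

| flask | G | X | L | time |
|---|---|---|---|---|
| grey | 80.0 mM | 88.0 mM |  |  |
| red | 48.0 mM | 56.0 mM |  |  |
| teal | 80.0 mM | 88.0 mM | 24.0 mM |  |
| green | 160 mM | 88.0 mM |  |  |
| violet | 400 mM | 440 mM |  | 55 min |

| grey run: time / min | grey run: [L] / mM | red run: time / min | red run: [L] / mM | teal run: time / min | teal run: [L] / mM | green run: time / min | green run: [L] / mM |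
|---|---|---|---|---|---|---|---|
| 2.2 | 4.5 | 2.2 | 2.9 | 2.2 | 28.9 | 2.2 | 8.8 |
| 4.2 | 8.2 | 4.2 | 3.5 | 4.2 | 31.3 | 4.2 | 15.8 |
| 8.0 | 14.1 | 8.0 | 6.3 | 8.0 | 38.9 | 8.0 | 26.3 |
| 15 | 22.6 | 15 | 10.6 | 15 | 46.1 | 15 | 39.9 |
| 29 | 33.6 | 29 | 16.9 | 29 | 58.0 | 29 | 56.5 |
| 55 | 43.9 | 55 | 22.6 | 55 | 68.5 | 55 | 68.2 |

(standard deviation of a reading: 0.4 mM)

- apparent order in [G] of the starting rate, round the charge of the grey run (the rate where two percent of its G have turned into L) (one fixed amount of L, the same in the runs compared)
- apparent order in [X] of the starting rate, round the charge of the grey run (the rate where two percent of its G have turned into L)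
- the red run starts with 32.0 mM less of G and of X than the grey run, and with no L. Compared where both hold the same amount of G, once fifteen percent of what the red run was charged with has turned into L, is the red run faster, slower or alike (within a tenth)?
- L in the violet run at 55 min, as a share of the G charged

- Overall: G + X -> L.
- Constant volume, constant temperature.
- Bound and free are read together.
- "The second partner" is X.
- An order is taken over about fifteen percent of the charge, up and down.

Our zero of the scale is a flask in which G and X simply meet in pairs and nothing else happens. It needs one number. We read 0.301 /M/min from the grey run up to 8.0 min and call it the pair constant, the apparent second-order rate constant: rate divided by the product of G and X.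

With this constant held, the pair law puts the grey run at 60.9% of its G at 55 min. The reading is lower, so the grey run keeps a fraction 0.901 of its yardstick. The same law puts the violet run at 91.2%. A cheap step is to multiply the two, and as our own estimate we commit to 82.1%.

Your forecast has orders of 0.98 in G and 0.78 in X, the red run faster than the grey run at equal G, and 81% for the violet run. That last figure is a little under ours. We take over your reading of the teal run, “so L does not inhibit”, and so we do not charge the grey shortfall to L.

The flask gives orders of 1.0 in G and 0.76 in X, the red run faster, and 77.4% for the violet run, with these steps:

    G + X → L (0.4746 /M/min)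
    2 X ⇌ X2, settled at all times (4.660 /M)
    2 X → Ek (0.2136 /M/min)

That share stands 14 percentage points short of the yardstick from the pair constant 0.301 /M/min. The main reason is the step that takes two X to Ek: the violet run with that step taken away reaches 89.8%, against 77.4% with it. Set against the red run, the same constant puts half of its G at 55.5 min, and the red run got there later, at 61.3 min.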